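**Plan**

1. Cuts: ring B at C6=C7 (Knoevenagel) and C5–C6 (diazoacetate homologation); ring A at C2=C3 and C4–C4a together, in one annulation with a two-carbon C3–C4 unit from methyl propiolate; the chain at C1–C8a (Michael addition).
2. Forward: the C1–C8a bond by organocatalytic Michael addition of a β-keto ester to an enal; then ring A by a domino enamine Michael addition/intramolecular Wittig olefination; then ring B by Roskamp homologation and Knoevenagel closure.
3. Enabling feature: C4a is α to the C5 carbonyl (an enamine carbon while C5 is an aldehyde) and stands 1,4 to C2, which is a ketone carbon before ring A exists. The C3–C4(CO2Me) unit of ring A is a β-phosphonioacrylate: its ester-bearing carbon is electrophilic and its other carbon becomes the ylide.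
4. Helpers: the C1 ester is carried as CH2OSi (a β-keto ester C–H would quench the ylide) and the C7 ketone as an OSi carbinol (so only one ketone is within reach of the ylide); both are oxidised back in one step.
5. Stereochemistry: C8a from the iminium catalyst; C1 by thermodynamic ketalisation (trans to the C8a branch); C4a and C4 from the chiral enamine and the synclinal Michael transition state; the cis ring fusion is carried through under non-epimerising conditions.

Key step: step 10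

Remark: the silyloxy carbinol carbon of the side chain (future C7) comes from racemic 5, is carried as a 1:1 epimer mixture drawn without configuration, and is planarised in step 13; the acetal carbons of 9–13 are anomer mixtures. Target numbering (C1–C8a) is used for carbons that end up in the target.

**Route**

Step 1
Reactants: 1 heptadecanoyl chloride; 2 Meldrum's acid
Product: 4 methyl 3-oxononadecanoate, via acyl Meldrum's acid 3 (not isolated)
Conditions: pyridine, CH2Cl2, 0 °C to rt; then MeOH, reflux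
Reagents that add atoms: methanol, CO
Why: C-acylation of Meldrum's acid followed by methanolysis with loss of acetone and CO2 is the standard β-keto ester synthesis for long-chain acid chlorides.

Step 2
Reactants: 5 2-hexadecyloxirane (racemic)
Product: 6 icos-1-en-4-ol (racemic)
Conditions: CH2=CHMgBr, CuI (10 mol %), THF, −30 °C; then dilute HCl
Reagents that add atoms: vinylmagnesium bromide, C=C[Mg]Br
Why: copper-catalysed Grignard opening of a terminal epoxide at its CH2 terminus should give the homoallylic alcohol, whose carbinol carbon is only a masked ketone and needs no control.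

Step 3
Reactants: 6 icos-1-en-4-ol
Product: 7 tert-butyl(icos-1-en-4-yloxy)diphenylsilane
Conditions: t-BuPh2SiCl, imidazole, DMF, rt
Reagents that add atoms: tert-butyl(chloro)diphenylsilane, CC(C)(C)[Si](Cl)(c1ccccc1)c1ccccc1
Why: silylation of the secondary alcohol with a group that should survive the acidic steps 5 and 8.

Step 4
Reactants: 7 tert-butyl(icos-1-en-4-yloxy)diphenylsilane
Product: 8 (2E)-5-[(tert-butyldiphenylsilyl)oxy]henicos-2-enal
Conditions: crotonaldehyde (5 equiv), RuCl2(=CHPh)(H2IMes)(PCy3) (second-generation Grubbs catalyst, 3 mol %), CH2Cl2, 40 °C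
Reagents that add atoms: crotonaldehyde, C/C=C/C=O
Why: olefin cross-metathesis of a terminal alkene with crotonaldehyde should give the E-enal.

Step 5
Reactants: 4 methyl 3-oxononadecanoate; 8 (2E)-5-[(tert-butyldiphenylsilyl)oxy]henicos-2-enal
Product: 10 methyl (4R)-4-{2-[(tert-butyldiphenylsilyl)oxy]octadecyl}-6-hexadecyl-2-methoxy-3,4-dihydro-2H-pyran-5-carboxylate, via hemiacetal 9 (not isolated)
Conditions: (S)-2-{bis[3,5-bis(trifluoromethyl)phenyl][(trimethylsilyl)oxy]methyl}pyrrolidine (10 mol %), PhCO2H (10 mol %), toluene, rt; then MeOH, PPTS, rt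
Reagents that add atoms: methanol, CO
Why: iminium-catalysed Michael addition of a β-keto ester to an enal, in which the (S)-diarylprolinol silyl ether blocks one face of the E-iminium ion and so sets the future C8a (4R in 10); the adduct closes to the cyclic hemiacetal and is trapped as the methyl acetal.

Step 6
Reactants: 10 methyl (4R)-4-{2-[(tert-butyldiphenylsilyl)oxy]octadecyl}-6-hexadecyl-2-methoxy-3,4-dihydro-2H-pyran-5-carboxylate
Product: 11 [(4R)-4-{2-[(tert-butyldiphenylsilyl)oxy]octadecyl}-6-hexadecyl-2-methoxy-3,4-dihydro-2H-pyran-5-yl]methanol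
Conditions: i-Bu2AlH (3 equiv), CH2Cl2, −78 to −20 °C; Rochelle salt
Reagents that add atoms: none
Why: hydride reduction of the conjugated ester to the allylic alcohol (acetal and silyl ether inert) lowers the future C1 carboxyl to the alcohol level, so that the later ylide meets no β-dicarbonyl C–H.

Step 7
Reactants: 11 [(4R)-4-{2-[(tert-butyldiphenylsilyl)oxy]octadecyl}-6-hexadecyl-2-methoxy-3,4-dihydro-2H-pyran-5-yl]methanol
Product: 12 (4R)-5-{[(tert-butyldiphenylsilyl)oxy]methyl}-4-{2-[(tert-butyldiphenylsilyl)oxy]octadecyl}-6-hexadecyl-2-methoxy-3,4-dihydro-2H-pyran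
Conditions: t-BuPh2SiCl, imidazole, CH2Cl2, rt
Reagents that add atoms: tert-butyl(chloro)diphenylsilane, CC(C)(C)[Si](Cl)(c1ccccc1)c1ccccc1
Why: silylation of the primary allylic alcohol under non-acidic conditions that leave the enol ether intact.

Step 8
Reactants: 12 (4R)-5-{[(tert-butyldiphenylsilyl)oxy]methyl}-4-{2-[(tert-butyldiphenylsilyl)oxy]octadecyl}-6-hexadecyl-2-methoxy-3,4-dihydro-2H-pyran
Product: 14 (3R,4R)-4-{[(tert-butyldiphenylsilyl)oxy]methyl}-3-{2-[(tert-butyldiphenylsilyl)oxy]octadecyl}-5-oxohenicosanal, via dimethoxyoxane 13 (not isolated)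
Conditions: PPTS, MeOH, 40 °C; then 1 M HCl, THF, rt
Reagents that add atoms: water, O
Why: reversible acid-catalysed addition of methanol to the enol ether should let the new centre (future C1) settle in the oxane chair that has CH2OSi and the neighbouring branch trans-diequatorial, and acetal hydrolysis then frees ketone and aldehyde without touching that centre.

Step 9
Reactants: 15 triphenylphosphonium tetrafluoroborate; 16 methyl propiolate
Product: 17 [(E)-3-methoxy-3-oxoprop-1-en-1-yl]triphenylphosphonium tetrafluoroborate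
Conditions: CH2Cl2, 0 °C to rt
Reagents that add atoms: none
Why: conjugate addition of the phosphine to the propiolate and protonation by its own acid (the known addition of phosphonium salts to activated alkynes) should give the β-phosphonioacrylate salt.

Step 10
Reactants: 14 (3R,4R)-4-{[(tert-butyldiphenylsilyl)oxy]methyl}-3-{2-[(tert-butyldiphenylsilyl)oxy]octadecyl}-5-oxohenicosanal; 17 [(E)-3-methoxy-3-oxoprop-1-en-1-yl]triphenylphosphonium tetrafluoroborate; 18 (R)-2-{diphenyl[(trimethylsilyl)oxy]methyl}pyrrolidine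
Product: 21 methyl (1R,4S,5S,6S)-4-{[(tert-butyldiphenylsilyl)oxy]methyl}-5-{2-[(tert-butyldiphenylsilyl)oxy]octadecyl}-6-formyl-3-hexadecylcyclohex-2-ene-1-carboxylate, via enamine 19 (not isolated), via iminium salt 20 (not isolated)
Conditions: 18 (1.05 equiv), 4 Å molecular sieves, CH2Cl2, rt; then 17, CH2Cl2/MeCN, −20 °C to rt; then aq. NaHCO3
Reagents that add atoms: water, O
Why: Proposed new method: only the aldehyde condenses with amine 18, and the enamine 19 (nucleophilic at the future C4a) should add to the ester-bearing carbon of 17, the carbon β to phosphorus, because the cationic phosphonium group and not the ester directs conjugate addition (the regiochemistry of phosphine-catalysed α-additions to propiolates); the iminium ylide so formed attacks the only ketone in the molecule (the future C2), and the oxaphosphetane collapses to the C2=C3 alkene and Ph3PO, so that ring A closes by 6-exo-trig addition to the carbonyl in the mode of an intramolecular Wittig reaction. The closest known reaction types are the annulation of enolates with vinylphosphonium salts (Michael addition, then intramolecular Wittig olefination) and the enamine Michael addition of aldehydes to nitroalkenes with diarylprolinol silyl ethers. C4a is controlled by the amine, whose diphenyl(silyloxy)methyl group blocks one face of the E-enamine; the (R)-amine is the enantiomer that should give the 6S centre of 21 (the sense known for nitroalkene acceptors, where the (S)-amine gives the opposite configuration). C4 is controlled by the compact synclinal transition state of an E-enamine with an E-acceptor, which places the ester on C4 syn to the C8a chain (the analogue of the syn adducts from nitroalkenes); C1 and C8a are not touched. The step needs C–C bond formation at C4 rather than C3 and ring closure faster than protonation of the ylide (which would end in loss of Ph3P): the first is secured by the phosphonium group, the second by the substrate, which has no C–H acid stronger than the conjugate acid of the ylide (C1 carries CH2OSi and not CO2Me, C7 is an ether) and no second ketone, and by the aprotic medium with a preformed enamine.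

Step 11
Reactants: 21 methyl (1R,4S,5S,6S)-4-{[(tert-butyldiphenylsilyl)oxy]methyl}-5-{2-[(tert-butyldiphenylsilyl)oxy]octadecyl}-6-formyl-3-hexadecylcyclohex-2-ene-1-carboxylate
Product: 22 methyl (1R,4S,5S,6S)-4-{[(tert-butyldiphenylsilyl)oxy]methyl}-5-{2-[(tert-butyldiphenylsilyl)oxy]octadecyl}-3-hexadecyl-6-(3-methoxy-3-oxopropanoyl)cyclohex-2-ene-1-carboxylate
Conditions: N2CHCO2Me (1.5 equiv), SnCl2 (10 mol %), CH2Cl2, rt
Reagents that add atoms: methyl diazoacetate, COC(=O)C=[N+]=[N-]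
Why: the Roskamp reaction (Lewis acid-catalysed insertion of a diazoacetate into the aldehyde C–H) should give the β-keto ester under nearly neutral conditions that spare the α-stereocentre (future C4a).

Step 12
Reactants: 22 methyl (1R,4S,5S,6S)-4-{[(tert-butyldiphenylsilyl)oxy]methyl}-5-{2-[(tert-butyldiphenylsilyl)oxy]octadecyl}-3-hexadecyl-6-(3-methoxy-3-oxopropanoyl)cyclohex-2-ene-1-carboxylate
Product: 23 methyl (1R,4S,5S,6S)-3-hexadecyl-4-(hydroxymethyl)-5-(2-hydroxyoctadecyl)-6-(3-methoxy-3-oxopropanoyl)cyclohex-2-ene-1-carboxylate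
Conditions: HF·pyridine, pyridine, THF, 0 °C to rt
Reagents that add atoms: none
Why: buffered fluoride cleavage of both silyl ethers avoids the basic conditions that could epimerise the centre next to the ketone.

Step 13
Reactants: 23 methyl (1R,4S,5S,6S)-3-hexadecyl-4-(hydroxymethyl)-5-(2-hydroxyoctadecyl)-6-(3-methoxy-3-oxopropanoyl)cyclohex-2-ene-1-carboxylate
Product: 24 (1S,4R,5S,6R)-2-hexadecyl-4-(methoxycarbonyl)-5-(3-methoxy-3-oxopropanoyl)-6-(2-oxooctadecyl)cyclohex-2-ene-1-carboxylic acid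
Conditions: CrO3, H2SO4, H2O, acetone, 0 °C
Reagents that add atoms: chromium trioxide (Jones reagent), O=[Cr](=O)=O
Why: Jones oxidation should take the secondary alcohol to the C7 ketone and the primary alcohol to the C1 acid in one operation, removing both oxidation-level helpers together.

Step 14
Reactants: 24 (1S,4R,5S,6R)-2-hexadecyl-4-(methoxycarbonyl)-5-(3-methoxy-3-oxopropanoyl)-6-(2-oxooctadecyl)cyclohex-2-ene-1-carboxylic acid
Product: 25 (1S,4R,4aS,8aR)-2,7-dihexadecyl-4,6-bis(methoxycarbonyl)-5-oxo-1,4,4a,5,8,8a-hexahydronaphthalene-1-carboxylic acid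
Conditions: ethylenediammonium diacetate (20 mol %), 4 Å molecular sieves, CH2Cl2, rt
Reagents that add atoms: none
Why: intramolecular Knoevenagel condensation of the β-keto ester CH2 with the 1,5-related ketone should close ring B, the cis fusion being fixed by the existing C4a and C8a centres and the mild ammonium acetate catalyst chosen to avoid enolisation towards C4a.

Step 15
Reactants: 25 (1S,4R,4aS,8aR)-2,7-dihexadecyl-4,6-bis(methoxycarbonyl)-5-oxo-1,4,4a,5,8,8a-hexahydronaphthalene-1-carboxylic acid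
Product: 26 trimethyl (1S,4R,4aS,8aR)-2,7-dihexadecyl-5-oxo-1,4,4a,5,8,8a-hexahydronaphthalene-1,4,6-tricarboxylate
Conditions: Me3SiCHN2, MeOH/toluene (1:4), 0 °C
Reagents that add atoms: (trimethylsilyl)diazomethane, C[Si](C)(C)C=[N+]=[N-]
Why: esterification with a diazoalkane is neutral, so the epimerisable C1, C4 and C4a centres and the deconjugated C2=C3 alkene should be safe.

**Compound list**

1 | heptadecanoyl chloride | CCCCCCCCCCCCCCCCC(=O)Cl | starting material
2 | Meldrum's acid (2,2-dimethyl-1,3-dioxane-4,6-dione) | CC1(C)OC(=O)CC(=O)O1 | starting material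
3 | 5-(1-hydroxyheptadecylidene)-2,2-dimethyl-1,3-dioxane-4,6-dione | CCCCCCCCCCCCCCCCC(O)=C1C(=O)OC(C)(C)OC1=O | intermediate
4 | methyl 3-oxononadecanoate | CCCCCCCCCCCCCCCCC(=O)CC(=O)OC | intermediate
5 | 2-hexadecyloxirane (1,2-epoxyoctadecane), racemic | CCCCCCCCCCCCCCCCC1CO1 | starting material
6 | icos-1-en-4-ol, racemic | C=CCC(O)CCCCCCCCCCCCCCCC | intermediate
7 | tert-butyl(icos-1-en-4-yloxy)diphenylsilane, racemic | C=CCC(O[Si](c1ccccc1)(c1ccccc1)C(C)(C)C)CCCCCCCCCCCCCCCC | intermediate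
8 | (2E)-5-[(tert-butyldiphenylsilyl)oxy]henicos-2-enal, racemic at C5 | O=C/C=C/CC(O[Si](c1ccccc1)(c1ccccc1)C(C)(C)C)CCCCCCCCCCCCCCCC | intermediate
9 | methyl (4R)-4-{2-[(tert-butyldiphenylsilyl)oxy]octadecyl}-6-hexadecyl-2-hydroxy-3,4-dihydro-2H-pyran-5-carboxylate (anomers, side-chain epimers) | COC(=O)C1=C(CCCCCCCCCCCCCCCC)OC(O)C[C@H]1CC(O[Si](c2ccccc2)(c2ccccc2)C(C)(C)C)CCCCCCCCCCCCCCCC | intermediate
10 | methyl (4R)-4-{2-[(tert-butyldiphenylsilyl)oxy]octadecyl}-6-hexadecyl-2-methoxy-3,4-dihydro-2H-pyran-5-carboxylate | COC(=O)C1=C(CCCCCCCCCCCCCCCC)OC(OC)C[C@H]1CC(O[Si](c2ccccc2)(c2ccccc2)C(C)(C)C)CCCCCCCCCCCCCCCC | intermediate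
11 | [(4R)-4-{2-[(tert-butyldiphenylsilyl)oxy]octadecyl}-6-hexadecyl-2-methoxy-3,4-dihydro-2H-pyran-5-yl]methanol | OCC1=C(CCCCCCCCCCCCCCCC)OC(OC)C[C@H]1CC(O[Si](c2ccccc2)(c2ccccc2)C(C)(C)C)CCCCCCCCCCCCCCCC | intermediate
12 | (4R)-5-{[(tert-butyldiphenylsilyl)oxy]methyl}-4-{2-[(tert-butyldiphenylsilyl)oxy]octadecyl}-6-hexadecyl-2-methoxy-3,4-dihydro-2H-pyran | CC(C)(C)[Si](c2ccccc2)(c2ccccc2)OCC1=C(CCCCCCCCCCCCCCCC)OC(OC)C[C@H]1CC(O[Si](c2ccccc2)(c2ccccc2)C(C)(C)C)CCCCCCCCCCCCCCCC | intermediate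
13 | (3R,4R)-3-{[(tert-butyldiphenylsilyl)oxy]methyl}-4-{2-[(tert-butyldiphenylsilyl)oxy]octadecyl}-2-hexadecyl-2,6-dimethoxyoxane (anomers at C2 and C6) | COC1(CCCCCCCCCCCCCCCC)OC(OC)C[C@@H](CC(O[Si](c2ccccc2)(c2ccccc2)C(C)(C)C)CCCCCCCCCCCCCCCC)[C@@H]1CO[Si](c2ccccc2)(c2ccccc2)C(C)(C)C | intermediate
14 | (3R,4R)-4-{[(tert-butyldiphenylsilyl)oxy]methyl}-3-{2-[(tert-butyldiphenylsilyl)oxy]octadecyl}-5-oxohenicosanal | O=CC[C@@H](CC(O[Si](c1ccccc1)(c1ccccc1)C(C)(C)C)CCCCCCCCCCCCCCCC)[C@H](CO[Si](c1ccccc1)(c1ccccc1)C(C)(C)C)C(=O)CCCCCCCCCCCCCCCC | intermediate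
15 | triphenylphosphonium tetrafluoroborate | [PH+](c1ccccc1)(c1ccccc1)c1ccccc1.F[B-](F)(F)F | starting material
16 | methyl propiolate | C#CC(=O)OC | starting material
17 | [(E)-3-methoxy-3-oxoprop-1-en-1-yl]triphenylphosphonium tetrafluoroborate | COC(=O)/C=C/[P+](c1ccccc1)(c1ccccc1)c1ccccc1.F[B-](F)(F)F | intermediate
18 | (R)-2-{diphenyl[(trimethylsilyl)oxy]methyl}pyrrolidine | C[Si](C)(C)OC(c1ccccc1)(c1ccccc1)[C@H]1CCCN1 | starting material
19 | E-enamine of aldehyde 14 with amine 18 (N–CH=CH in place of OHC–CH2) | C[Si](C)(C)OC(c1ccccc1)(c1ccccc1)[C@H]1CCCN1/C=C/[C@@H](CC(O[Si](c1ccccc1)(c1ccccc1)C(C)(C)C)CCCCCCCCCCCCCCCC)[C@H](CO[Si](c1ccccc1)(c1ccccc1)C(C)(C)C)C(=O)CCCCCCCCCCCCCCCC | intermediate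
20 | iminium tetrafluoroborate of aldehyde 21 with amine 18 (CH=N+ in place of CH=O) | CCCCCCCCCCCCCCCCC1=C[C@@H](C(=O)OC)[C@@H](C=[N+]2CCC[C@@H]2C(O[Si](C)(C)C)(c2ccccc2)c2ccccc2)[C@@H](CC(O[Si](c2ccccc2)(c2ccccc2)C(C)(C)C)CCCCCCCCCCCCCCCC)[C@@H]1CO[Si](c2ccccc2)(c2ccccc2)C(C)(C)C.F[B-](F)(F)F | intermediate
21 | methyl (1R,4S,5S,6S)-4-{[(tert-butyldiphenylsilyl)oxy]methyl}-5-{2-[(tert-butyldiphenylsilyl)oxy]octadecyl}-6-formyl-3-hexadecylcyclohex-2-ene-1-carboxylate | CCCCCCCCCCCCCCCCC1=C[C@@H](C(=O)OC)[C@@H](C=O)[C@@H](CC(O[Si](c2ccccc2)(c2ccccc2)C(C)(C)C)CCCCCCCCCCCCCCCC)[C@@H]1CO[Si](c2ccccc2)(c2ccccc2)C(C)(C)C | intermediate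
22 | methyl (1R,4S,5S,6S)-4-{[(tert-butyldiphenylsilyl)oxy]methyl}-5-{2-[(tert-butyldiphenylsilyl)oxy]octadecyl}-3-hexadecyl-6-(3-methoxy-3-oxopropanoyl)cyclohex-2-ene-1-carboxylate | CCCCCCCCCCCCCCCCC1=C[C@@H](C(=O)OC)[C@@H](C(=O)CC(=O)OC)[C@@H](CC(O[Si](c2ccccc2)(c2ccccc2)C(C)(C)C)CCCCCCCCCCCCCCCC)[C@@H]1CO[Si](c2ccccc2)(c2ccccc2)C(C)(C)C | intermediate
23 | methyl (1R,4S,5S,6S)-3-hexadecyl-4-(hydroxymethyl)-5-(2-hydroxyoctadecyl)-6-(3-methoxy-3-oxopropanoyl)cyclohex-2-ene-1-carboxylate | CCCCCCCCCCCCCCCCC1=C[C@@H](C(=O)OC)[C@@H](C(=O)CC(=O)OC)[C@@H](CC(O)CCCCCCCCCCCCCCCC)[C@@H]1CO | intermediate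
24 | (1S,4R,5S,6R)-2-hexadecyl-4-(methoxycarbonyl)-5-(3-methoxy-3-oxopropanoyl)-6-(2-oxooctadecyl)cyclohex-2-ene-1-carboxylic acid | CCCCCCCCCCCCCCCCC1=C[C@@H](C(=O)OC)[C@@H](C(=O)CC(=O)OC)[C@@H](CC(=O)CCCCCCCCCCCCCCCC)[C@@H]1C(=O)O | intermediate
25 | (1S,4R,4aS,8aR)-2,7-dihexadecyl-4,6-bis(methoxycarbonyl)-5-oxo-1,4,4a,5,8,8a-hexahydronaphthalene-1-carboxylic acid | CCCCCCCCCCCCCCCCC1=C[C@@H](C(=O)OC)[C@H]2C(=O)C(C(=O)OC)=C(CCCCCCCCCCCCCCCC)C[C@H]2[C@@H]1C(=O)O | intermediate
26 | trimethyl (1S,4R,4aS,8aR)-2,7-dihexadecyl-5-oxo-1,4,4a,5,8,8a-hexahydronaphthalene-1,4,6-tricarboxylate | CCCCCCCCCCCCCCCCC1=C[C@@H](C(=O)OC)[C@H]2C(=O)C(C(=O)OC)=C(CCCCCCCCCCCCCCCC)C[C@H]2[C@@H]1C(=O)OC | target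

**Step count and risks**

Total step count: 15. Longest linear sequence: 13 steps (5 to 26 through steps 2–8 and 10–15).

Steps most likely to fail:

1. Step 10 (Proposed new method). The ylide may be protonated, with subsequent loss of Ph3P, before it reaches the ketone; the amine may add to 17; or the resident C8a centre may erode the facial control of the amine. Fallback, with the two bond formations separated and known reaction types only, setting out from 14 and returning at 21: the enamine of 14 with 18 is alkylated with 17 in MeCN containing one equivalent of PhCO2H, which protonates the ylide at once, and hydrolysis should give {(2R,3S,4R,5R)-5-{[(tert-butyldiphenylsilyl)oxy]methyl}-4-{2-[(tert-butyldiphenylsilyl)oxy]octadecyl}-3-formyl-2-(methoxycarbonyl)-6-oxodocosyl}triphenylphosphonium tetrafluoroborate F1 (Michael alkylation of an enamine by a vinylphosphonium salt). The aldehyde is masked with HC(OMe)3, PPTS and MeOH as the dimethyl acetal salt F2. The ylide is then made with KN(SiMe3)2 in THF at −78 °C and should close ring A on warming by intramolecular Wittig olefination of the ketone to methyl (1R,4S,5S,6S)-4-{[(tert-butyldiphenylsilyl)oxy]methyl}-5-{2-[(tert-butyldiphenylsilyl)oxy]octadecyl}-6-(dimethoxymethyl)-3-hexadecylcyclohex-2-ene-1-carboxylate F3. Aqueous oxalic acid in THF returns to 21.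

2. Step 8. The protonation that creates the future C1 may show poor facial control, or the allylic silyl ether may ionise under acid. Fallback that sets both chain stereocentres in one C–C bond formation, setting out from enal 8 and returning at 14: commercial 2-octadecanone is formylated (HCO2Et, NaH) and O-silylated (t-BuPh2SiCl, Et3N) to (E)-1-[(tert-butyldiphenylsilyl)oxy]nonadec-1-en-3-one F4. Conjugate hydrosilylation with Et3SiH and catalytic [(Ph3P)CuH]6 should give the Z enol silane tert-butyl{[(2Z)-3-[(triethylsilyl)oxy]nonadec-2-en-1-yl]oxy}diphenylsilane F5. Mukaiyama–Michael addition of F5 to 8 under iminium catalysis with 5-benzyl-2-tert-butyl-3-methylimidazolidin-4-one trifluoroacetate (the enantiomer that blocks the same enal face as the catalyst of step 5) should give 14 directly.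

3. Step 14. Enolisation of the C5 ketone under amine catalysis may epimerise C4a and lose the cis ring fusion, or dehydration may stall at the hindered ketone. Fallback that closes ring B by an irreversible olefination, setting out from 21 and returning at 25: Pinnick oxidation (NaClO2, NaH2PO4, 2-methylbut-2-ene) of 21 should give (1S,2R,5S,6S)-5-{[(tert-butyldiphenylsilyl)oxy]methyl}-6-{2-[(tert-butyldiphenylsilyl)oxy]octadecyl}-4-hexadecyl-2-(methoxycarbonyl)cyclohex-3-ene-1-carboxylic acid F6. Activation with carbonyldiimidazole and C-acylation of trimethyl phosphonoacetate (MgCl2, Et3N) should give the β-keto phosphonate methyl (1R,4S,5S,6S)-4-{[(tert-butyldiphenylsilyl)oxy]methyl}-5-{2-[(tert-butyldiphenylsilyl)oxy]octadecyl}-6-[2-(dimethoxyphosphoryl)-3-methoxy-3-oxopropanoyl]-3-hexadecylcyclohex-2-ene-1-carboxylate F7. Desilylation and Jones oxidation as in steps 12 and 13 should give (1S,4R,5S,6R)-5-[2-(dimethoxyphosphoryl)-3-methoxy-3-oxopropanoyl]-2-hexadecyl-4-(methoxycarbonyl)-6-(2-oxooctadecyl)cyclohex-2-ene-1-carboxylic acid F8. Intramolecular Horner–Wadsworth–Emmons reaction under Masamune–Roush conditions (LiCl, i-Pr2NEt, MeCN, 0 °C) should then close ring B to 25.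

Further compounds
F1 | step 10 | {(2R,3S,4R,5R)-5-{[(tert-butyldiphenylsilyl)oxy]methyl}-4-{2-[(tert-butyldiphenylsilyl)oxy]octadecyl}-3-formyl-2-(methoxycarbonyl)-6-oxodocosyl}triphenylphosphonium tetrafluoroborate | O=C[C@H]([C@H](C(=O)OC)C[P+](c1ccccc1)(c1ccccc1)c1ccccc1)[C@@H](CC(O[Si](c1ccccc1)(c1ccccc1)C(C)(C)C)CCCCCCCCCCCCCCCC)[C@H](CO[Si](c1ccccc1)(c1ccccc1)C(C)(C)C)C(=O)CCCCCCCCCCCCCCCC.F[B-](F)(F)F
F2 | step 10 | {(2R,3S,4R,5R)-5-{[(tert-butyldiphenylsilyl)oxy]methyl}-4-{2-[(tert-butyldiphenylsilyl)oxy]octadecyl}-3-(dimethoxymethyl)-2-(methoxycarbonyl)-6-oxodocosyl}triphenylphosphonium tetrafluoroborate | COC(OC)[C@H]([C@H](C(=O)OC)C[P+](c1ccccc1)(c1ccccc1)c1ccccc1)[C@@H](CC(O[Si](c1ccccc1)(c1ccccc1)C(C)(C)C)CCCCCCCCCCCCCCCC)[C@H](CO[Si](c1ccccc1)(c1ccccc1)C(C)(C)C)C(=O)CCCCCCCCCCCCCCCC.F[B-](F)(F)F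
F3 | step 10 | methyl (1R,4S,5S,6S)-4-{[(tert-butyldiphenylsilyl)oxy]methyl}-5-{2-[(tert-butyldiphenylsilyl)oxy]octadecyl}-6-(dimethoxymethyl)-3-hexadecylcyclohex-2-ene-1-carboxylate | CCCCCCCCCCCCCCCCC1=C[C@@H](C(=O)OC)[C@@H](C(OC)OC)[C@@H](CC(O[Si](c2ccccc2)(c2ccccc2)C(C)(C)C)CCCCCCCCCCCCCCCC)[C@@H]1CO[Si](c2ccccc2)(c2ccccc2)C(C)(C)C
F4 | step 8 | (E)-1-[(tert-butyldiphenylsilyl)oxy]nonadec-1-en-3-one | CCCCCCCCCCCCCCCCC(=O)/C=C/O[Si](c1ccccc1)(c1ccccc1)C(C)(C)C
F5 | step 8 | tert-butyl{[(2Z)-3-[(triethylsilyl)oxy]nonadec-2-en-1-yl]oxy}diphenylsilane | CCCCCCCCCCCCCCCC/C(O[Si](CC)(CC)CC)=C/CO[Si](c1ccccc1)(c1ccccc1)C(C)(C)C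
F6 | step 14 | (1S,2R,5S,6S)-5-{[(tert-butyldiphenylsilyl)oxy]methyl}-6-{2-[(tert-butyldiphenylsilyl)oxy]octadecyl}-4-hexadecyl-2-(methoxycarbonyl)cyclohex-3-ene-1-carboxylic acid | CCCCCCCCCCCCCCCCC1=C[C@@H](C(=O)OC)[C@@H](C(=O)O)[C@@H](CC(O[Si](c2ccccc2)(c2ccccc2)C(C)(C)C)CCCCCCCCCCCCCCCC)[C@@H]1CO[Si](c2ccccc2)(c2ccccc2)C(C)(C)C
F7 | step 14 | methyl (1R,4S,5S,6S)-4-{[(tert-butyldiphenylsilyl)oxy]methyl}-5-{2-[(tert-butyldiphenylsilyl)oxy]octadecyl}-6-[2-(dimethoxyphosphoryl)-3-methoxy-3-oxopropanoyl]-3-hexadecylcyclohex-2-ene-1-carboxylate | CCCCCCCCCCCCCCCCC1=C[C@@H](C(=O)OC)[C@@H](C(=O)C(C(=O)OC)P(=O)(OC)OC)[C@@H](CC(O[Si](c2ccccc2)(c2ccccc2)C(C)(C)C)CCCCCCCCCCCCCCCC)[C@@H]1CO[Si](c2ccccc2)(c2ccccc2)C(C)(C)C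
F8 | step 14 | (1S,4R,5S,6R)-5-[2-(dimethoxyphosphoryl)-3-methoxy-3-oxopropanoyl]-2-hexadecyl-4-(methoxycarbonyl)-6-(2-oxooctadecyl)cyclohex-2-ene-1-carboxylic acid | CCCCCCCCCCCCCCCCC1=C[C@@H](C(=O)OC)[C@@H](C(=O)C(C(=O)OC)P(=O)(OC)OC)[C@@H](CC(=O)CCCCCCCCCCCCCCCC)[C@@H]1C(=O)O
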